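**Pl

**Plan**

- Retrosynthetic cuts, in order: the O7–Si bond of a silyl ether; the C2–C3 bond of ring C, which opens the pyranone to an α-diazoketone at C3 and an aryl 3,4-dimethoxybenzyl ether at O1–C2; the C3=N2 unit back to an acetyl CH3; the O1–CH2 ether bond; the aryl–prenyl bonds at C6 and C8, each traced to a 1,1-dimethylallyl ether on O7.
- Forward: ring A is bought as 2,4-dihydroxyacetophenone (1). The C8 prenyl is placed by O-allylation and Claisen shift, ring B is joined as a benzyl ether on O1, a second Claisen shift places the C6 prenyl, O7 is silylated, the acetyl CH3 becomes CHN2, ring C is closed last and the silyl group is removed.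
- Enabling feature: C2 lies between ring oxygen O1 and the electron-rich ring B. In the open precursor it is therefore the CH2 of an aryl 3,4-dimethoxybenzyl ether, a doubly activated, hydridic C–H site six atoms from the acetyl carbon C3. The prenyl groups on C6 and C8 are meta to C4a and cannot reach a reactive centre at C3.
- Stereochemistry: C2 (S) is the only stereocentre. It is created in the ring closure by catalyst-controlled choice between the two enantiotopic benzylic hydrogens, and the single later step is run buffered so that ring C cannot open.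

Key step: step 8

Assumption: the sense of induction of the chiral dirhodium carboxylate on this substrate cannot be predicted with certainty. Rh2(PTTL)4 is defined as the catalyst enantiomer that gives 2S; a first run shows which one this is.

**Route**

Step 1
Reactants: 1 2,4-dihydroxyacetophenone; 2 tert-butyl 2-methylbut-3-en-2-yl carbonate
Product: 3 1-[2-hydroxy-4-(2-methylbut-3-en-2-yloxy)phenyl]ethanone
Conditions: Pd(PPh3)4 (5 mol%), 4 Å molecular sieves, THF, 0 °C to rt
Reagents that add atoms: none
Why: Tsuji–Trost O-allylation, in which zerovalent palladium ionises 2 with loss of CO2, the tert-butoxide formed deprotonates the free 4-OH (the 2-OH is held in a hydrogen bond to the acetyl group) and the phenoxide attacks the more substituted allyl terminus under kinetic control to give the tertiary ether.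

Step 2
Reactants: 3 1-[2-hydroxy-4-(2-methylbut-3-en-2-yloxy)phenyl]ethanone
Product: 4 1-[2,4-dihydroxy-3-(3-methylbut-2-en-1-yl)phenyl]ethanone
Conditions: PhNEt2, 180 °C
Reagents that add atoms: none
Why: Aromatic Claisen rearrangement, whose [3,3] shift turns the 1,1-dimethylallyl ether into a C-prenyl group and should favour C3 because the chelated 2-hydroxyacetophenone fixes double-bond character in the C3–C4 bond (a minor C5 isomer, if formed, is removed by chromatography).

Step 3
Reactants: 4 1-[2,4-dihydroxy-3-(3-methylbut-2-en-1-yl)phenyl]ethanone; 2 tert-butyl 2-methylbut-3-en-2-yl carbonate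
Product: 5 1-[2-hydroxy-3-(3-methylbut-2-en-1-yl)-4-(2-methylbut-3-en-2-yloxy)phenyl]ethanone
Conditions: Pd(PPh3)4 (5 mol%), 4 Å molecular sieves, THF, 0 °C to rt
Reagents that add atoms: none
Why: The same Tsuji–Trost O-allylation as in step 1, again selective for the non-chelated 4-OH, which one ortho prenyl group does not block.

Step 4
Reactants: 5 1-[2-hydroxy-3-(3-methylbut-2-en-1-yl)-4-(2-methylbut-3-en-2-yloxy)phenyl]ethanone; 6 3,4-dimethoxybenzyl bromide
Product: 7 1-[2-[(3,4-dimethoxyphenyl)methoxy]-3-(3-methylbut-2-en-1-yl)-4-(2-methylbut-3-en-2-yloxy)phenyl]ethanone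
Conditions: K2CO3, Bu4NI (cat.), DMF, 50 °C
Reagents that add atoms: none
Why: Williamson ether synthesis, in which carbonate deprotonates the chelated 2-OH and the reactive electron-rich benzylic bromide alkylates the hindered phenoxide on oxygen, while the tertiary allyl ether is inert to base and below its rearrangement temperature.

Step 5
Reactants: 7 1-[2-[(3,4-dimethoxyphenyl)methoxy]-3-(3-methylbut-2-en-1-yl)-4-(2-methylbut-3-en-2-yloxy)phenyl]ethanone
Product: 8 1-[2-[(3,4-dimethoxyphenyl)methoxy]-4-hydroxy-3,5-bis(3-methylbut-2-en-1-yl)phenyl]ethanone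
Conditions: PhNEt2, 170 °C
Reagents that add atoms: none
Why: Second aromatic Claisen rearrangement, which can end only at C5 because C3 carries a prenyl group and the para position carries the acetyl group, so it installs the second prenyl group and frees the 4-OH, with the amine solvent suppressing acid-catalysed chroman formation.

Step 6
Reactants: 8 1-[2-[(3,4-dimethoxyphenyl)methoxy]-4-hydroxy-3,5-bis(3-methylbut-2-en-1-yl)phenyl]ethanone
Product: 9 1-[4-(tert-butyldimethylsilyloxy)-2-[(3,4-dimethoxyphenyl)methoxy]-3,5-bis(3-methylbut-2-en-1-yl)phenyl]ethanone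
Conditions: TBSCl, imidazole, DMF, rt
Reagents that add atoms: tert-butyldimethylsilyl chloride, CC(C)(C)[Si](C)(C)Cl
Why: Standard silylation of the only free hydroxyl group, giving a silyl ether that is shielded by two ortho prenyl groups and can later be removed without base or strong acid.

Step 7
Reactants: 9 1-[4-(tert-butyldimethylsilyloxy)-2-[(3,4-dimethoxyphenyl)methoxy]-3,5-bis(3-methylbut-2-en-1-yl)phenyl]ethanone
Product: 11 2-diazo-1-[4-(tert-butyldimethylsilyloxy)-2-[(3,4-dimethoxyphenyl)methoxy]-3,5-bis(3-methylbut-2-en-1-yl)phenyl]ethanone, via trifluoroacetyl diketone 10 (not isolated)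
Conditions: LiN(SiMe3)2, THF, −78 °C; CF3CO2CH2CF3, −78 °C; cold aq HCl quench; then MsN3, Et3N, H2O (1 equiv), MeCN, rt
Reagents that add atoms: methanesulfonyl azide, CS(=O)(=O)N=[N+]=[N-] (the two nitrogen atoms of 11); 2,2,2-trifluoroethyl trifluoroacetate, O=C(OCC(F)(F)F)C(F)(F)F (the trifluoroacetyl group of 10 only)
Why: Regitz-type detrifluoroacetylative diazo transfer, in which the kinetic lithium enolate of the methyl ketone is C-acylated to the activated 1,3-diketone and the sulfonyl azide then delivers N2 to the central carbon while the trifluoroacetyl group leaves as the N-acylsulfonamide.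

Step 8
Reactants: 11 2-diazo-1-[4-(tert-butyldimethylsilyloxy)-2-[(3,4-dimethoxyphenyl)methoxy]-3,5-bis(3-methylbut-2-en-1-yl)phenyl]ethanone
Product: 12 (2S)-7-(tert-butyldimethylsilyloxy)-2-(3,4-dimethoxyphenyl)-6,8-bis(3-methylbut-2-en-1-yl)-2,3-dihydro-4H-chromen-4-one
Conditions: dirhodium tetrakis[N-phthaloyl-tert-leucinate], Rh2(PTTL)4 (1 mol%, enantiomer chosen for the 2S configuration), CH2Cl2, 0 °C, slow addition of 11 to a final 0.01 M
Reagents that add atoms: none
Why: The dirhodium carboxylate expels N2 from 11 to give an electrophilic rhodium carbenoid at the future C3, which inserts through a concerted, asynchronous, hydride-transfer-like three-centre transition state into one C–H bond of the O–CH2–aryl group, forming the C2–C3 bond and delivering that hydrogen to C3. The closest known reaction type is the intramolecular carbenoid C–H insertion of ortho-alkoxyaryl α-diazoketones to chroman-4-ones under chiral dirhodium carboxylate catalysis. Ring C is closed as a six-membered ring by 1,6 C–H insertion through a chair-like transition state made up of C3, C4, C4a, C8a, O1 and C2. C2 is the only new stereocentre and, since insertion occurs with retention at carbon, its configuration is decided by which of the two enantiotopic benzylic hydrogens the chiral carboxylate pocket presents to the carbenoid (catalyst control). The step needs C–H insertion to outrun attack of the carbenoid on the O1 lone pair (five-membered oxonium ylide, then 1,2-benzyl shift), cyclopropanation of the prenyl alkenes and carbenoid dimerisation. The substrate secures this because the C2–H bonds are activated both by O1 and by ring B, which stabilises the positive charge building at C2, because O1 is a weakly nucleophilic aryl ether oxygen conjugated to the acyl group and flanked by the C8 prenyl group, and because both prenyl groups are meta to the acyl-bearing carbon and cannot reach C3, leaving only bimolecular side reactions that slow addition at high dilution suppresses.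

Step 9
Reactants: 12 (2S)-7-(tert-butyldimethylsilyloxy)-2-(3,4-dimethoxyphenyl)-6,8-bis(3-methylbut-2-en-1-yl)-2,3-dihydro-4H-chromen-4-one
Product: 13 (2S)-2-(3,4-dimethoxyphenyl)-7-hydroxy-6,8-bis(3-methylbut-2-en-1-yl)-2,3-dihydro-4H-chromen-4-one (IN0946)
Conditions: Bu4NF, AcOH (1:1), THF, 0 °C
Reagents that add atoms: none
Why: Fluoride-mediated desilylation, in which fluoride attacks silicon and the released phenoxide is protonated at once by acetic acid, so that no free base is present to open ring C by retro-oxa-Michael reaction and the C2 centre should stay untouched.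

**Compound list**

1 | 2,4-dihydroxyacetophenone | CC(=O)c1ccc(O)cc1O | starting material
2 | tert-butyl 2-methylbut-3-en-2-yl carbonate | C=CC(C)(C)OC(=O)OC(C)(C)C | starting material
3 | 1-[2-hydroxy-4-(2-methylbut-3-en-2-yloxy)phenyl]ethanone | CC(=O)c1ccc(OC(C)(C)C=C)cc1O | intermediate
4 | 1-[2,4-dihydroxy-3-(3-methylbut-2-en-1-yl)phenyl]ethanone | CC(=O)c1ccc(O)c(CC=C(C)C)c1O | intermediate
5 | 1-[2-hydroxy-3-(3-methylbut-2-en-1-yl)-4-(2-methylbut-3-en-2-yloxy)phenyl]ethanone | CC(=O)c1ccc(OC(C)(C)C=C)c(CC=C(C)C)c1O | intermediate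
6 | 3,4-dimethoxybenzyl bromide | COc1ccc(CBr)cc1OC | starting material
7 | 1-[2-[(3,4-dimethoxyphenyl)methoxy]-3-(3-methylbut-2-en-1-yl)-4-(2-methylbut-3-en-2-yloxy)phenyl]ethanone | CC(=O)c1ccc(OC(C)(C)C=C)c(CC=C(C)C)c1OCc1ccc(OC)c(OC)c1 | intermediate
8 | 1-[2-[(3,4-dimethoxyphenyl)methoxy]-4-hydroxy-3,5-bis(3-methylbut-2-en-1-yl)phenyl]ethanone | CC(=O)c1cc(CC=C(C)C)c(O)c(CC=C(C)C)c1OCc1ccc(OC)c(OC)c1 | intermediate
9 | 1-[4-(tert-butyldimethylsilyloxy)-2-[(3,4-dimethoxyphenyl)methoxy]-3,5-bis(3-methylbut-2-en-1-yl)phenyl]ethanone | CC(=O)c1cc(CC=C(C)C)c(O[Si](C)(C)C(C)(C)C)c(CC=C(C)C)c1OCc1ccc(OC)c(OC)c1 | intermediate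
10 | 1-[4-(tert-butyldimethylsilyloxy)-2-[(3,4-dimethoxyphenyl)methoxy]-3,5-bis(3-methylbut-2-en-1-yl)phenyl]-4,4,4-trifluorobutane-1,3-dione | O=C(CC(=O)C(F)(F)F)c1cc(CC=C(C)C)c(O[Si](C)(C)C(C)(C)C)c(CC=C(C)C)c1OCc1ccc(OC)c(OC)c1 | intermediate
11 | 2-diazo-1-[4-(tert-butyldimethylsilyloxy)-2-[(3,4-dimethoxyphenyl)methoxy]-3,5-bis(3-methylbut-2-en-1-yl)phenyl]ethanone | [N-]=[N+]=CC(=O)c1cc(CC=C(C)C)c(O[Si](C)(C)C(C)(C)C)c(CC=C(C)C)c1OCc1ccc(OC)c(OC)c1 | intermediate
12 | (2S)-7-(tert-butyldimethylsilyloxy)-2-(3,4-dimethoxyphenyl)-6,8-bis(3-methylbut-2-en-1-yl)-2,3-dihydro-4H-chromen-4-one | COc1ccc([C@@H]2CC(=O)c3cc(CC=C(C)C)c(O[Si](C)(C)C(C)(C)C)c(CC=C(C)C)c3O2)cc1OC | intermediate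
13 | (2S)-2-(3,4-dimethoxyphenyl)-7-hydroxy-6,8-bis(3-methylbut-2-en-1-yl)-2,3-dihydro-4H-chromen-4-one (IN0946) | COc1ccc([C@@H]2CC(=O)c3cc(CC=C(C)C)c(O)c(CC=C(C)C)c3O2)cc1OC | target

**Step count**

Total steps: 9. Longest linear sequence: 9 steps (1 to 13).

**Steps most likely to fail**

Step 8. The carbenoid may be diverted to the O1 lone pair, with oxonium ylide formation and 1,2-shift of the benzyl group in place of C–H insertion, or the catalyst may discriminate poorly between the two enantiotopic benzylic hydrogens. The fallback builds the C2 stereocentre by asymmetric conjugate addition to a chromone instead of by C–H insertion; it sets out from 5 and comes back to the route at 12. Compound 5 is rearranged directly (PhNEt2, 180 °C) to 1-[2,4-dihydroxy-3,5-bis(3-methylbut-2-en-1-yl)phenyl]ethanone F1. The non-chelated 4-OH is silylated (TBSCl, imidazole, DMF) to 1-[4-(tert-butyldimethylsilyloxy)-2-hydroxy-3,5-bis(3-methylbut-2-en-1-yl)phenyl]ethanone F2. Condensation with Me2NCH(OMe)2 (toluene, 90 °C) should give (E)-1-[4-(tert-butyldimethylsilyloxy)-2-hydroxy-3,5-bis(3-methylbut-2-en-1-yl)phenyl]-3-(dimethylamino)prop-2-en-1-one F3. This is cyclised with loss of dimethylamine (AcOH, toluene, 80 °C) to 7-(tert-butyldimethylsilyloxy)-6,8-bis(3-methylbut-2-en-1-yl)-4H-chromen-4-one F4. Enantioselective conjugate addition of 3,4-dimethoxyphenylboronic acid then follows under divalent palladium catalysis (Pd(OCOCF3)2, 4-tert-butyl-2-(pyridin-2-yl)-4,5-dihydrooxazole in the enantiomeric form that gives 2S, NH4PF6, H2O, ClCH2CH2Cl, 60 °C) and should deliver 12, which continues with step 9.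

Step 9. Transient phenoxide or fluoride basicity may open and reclose ring C (retro-oxa-Michael and oxa-Michael), eroding the enantiomeric purity set in step 8. The fallback avoids any protecting group on O7 and any base after ring closure, using the 1,1-dimethylallyl ether itself as the masked 7-OH and C6 prenyl group; it sets out from 7 and comes back at 13. Compound 7 is taken through the same diazo transfer as in step 7, via 1-[2-[(3,4-dimethoxyphenyl)methoxy]-3-(3-methylbut-2-en-1-yl)-4-(2-methylbut-3-en-2-yloxy)phenyl]-4,4,4-trifluorobutane-1,3-dione F5, to 2-diazo-1-[2-[(3,4-dimethoxyphenyl)methoxy]-3-(3-methylbut-2-en-1-yl)-4-(2-methylbut-3-en-2-yloxy)phenyl]ethanone F6. The C–H insertion of step 8 (Rh2(PTTL)4 as the single enantiomer selected for 2S, CH2Cl2, 0 °C, high dilution) should give (2S)-2-(3,4-dimethoxyphenyl)-8-(3-methylbut-2-en-1-yl)-7-(2-methylbut-3-en-2-yloxy)-2,3-dihydro-4H-chromen-4-one F7. A thermal Claisen rearrangement in neutral xylene at 130 °C can end only at C6 and should give 13 directly.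

Step 1. The π-allylpalladium intermediate may drift regiochemically, giving the linear prenyl ether or C-allylation, or the tertiary ether may re-ionise on prolonged contact with the catalyst. The fallback is the classical two-step propargylation and semi-hydrogenation; it sets out from 1 and comes back at 3. Compound 1 is alkylated on the 4-OH with 3-chloro-3-methylbut-1-yne (K2CO3, KI, CuI cat., acetone, reflux) to 1-[2-hydroxy-4-(2-methylbut-3-yn-2-yloxy)phenyl]ethanone F8. The alkyne is then reduced to the alkene (H2, Pd/CaCO3 poisoned with Pb(OAc)2, quinoline, EtOAc, rt) to give 3.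

**Further compounds**

F1 | step 8 | 1-[2,4-dihydroxy-3,5-bis(3-methylbut-2-en-1-yl)phenyl]ethanone | CC(=O)c1cc(CC=C(C)C)c(O)c(CC=C(C)C)c1O
F2 | step 8 | 1-[4-(tert-butyldimethylsilyloxy)-2-hydroxy-3,5-bis(3-methylbut-2-en-1-yl)phenyl]ethanone | CC(=O)c1cc(CC=C(C)C)c(O[Si](C)(C)C(C)(C)C)c(CC=C(C)C)c1O
F3 | step 8 | (E)-1-[4-(tert-butyldimethylsilyloxy)-2-hydroxy-3,5-bis(3-methylbut-2-en-1-yl)phenyl]-3-(dimethylamino)prop-2-en-1-one | CN(C)/C=C/C(=O)c1cc(CC=C(C)C)c(O[Si](C)(C)C(C)(C)C)c(CC=C(C)C)c1O
F4 | step 8 | 7-(tert-butyldimethylsilyloxy)-6,8-bis(3-methylbut-2-en-1-yl)-4H-chromen-4-one | O=c1ccoc2c1cc(CC=C(C)C)c(O[Si](C)(C)C(C)(C)C)c2CC=C(C)C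
F5 | step 9 | 1-[2-[(3,4-dimethoxyphenyl)methoxy]-3-(3-methylbut-2-en-1-yl)-4-(2-methylbut-3-en-2-yloxy)phenyl]-4,4,4-trifluorobutane-1,3-dione | O=C(CC(=O)C(F)(F)F)c1ccc(OC(C)(C)C=C)c(CC=C(C)C)c1OCc1ccc(OC)c(OC)c1
F6 | step 9 | 2-diazo-1-[2-[(3,4-dimethoxyphenyl)methoxy]-3-(3-methylbut-2-en-1-yl)-4-(2-methylbut-3-en-2-yloxy)phenyl]ethanone | [N-]=[N+]=CC(=O)c1ccc(OC(C)(C)C=C)c(CC=C(C)C)c1OCc1ccc(OC)c(OC)c1
F7 | step 9 | (2S)-2-(3,4-dimethoxyphenyl)-8-(3-methylbut-2-en-1-yl)-7-(2-methylbut-3-en-2-yloxy)-2,3-dihydro-4H-chromen-4-one | COc1ccc([C@@H]2CC(=O)c3ccc(OC(C)(C)C=C)c(CC=C(C)C)c3O2)cc1OC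
F8 | step 1 | 1-[2-hydroxy-4-(2-methylbut-3-yn-2-yloxy)phenyl]ethanone | CC(=O)c1ccc(OC(C)(C)C#C)cc1O
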